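**Retrosynthetic overview** (ring locants: O1, C2 methyl, C3 CH2OH, C4 acetate arm, C5 CO2Me, C6; TBS = tert-butyldimethylsilyl, TBSO = its oxy group)
1. The target is unveiled from its tris-TBS ether by one global desilylation; catechol and primary alcohol stay masked until then.
2. Key disconnection C4–C5: C5 is the α-carbon of the vinylogous carbonate O1–C6H=C5–CO2Me, and C4 is the β-carbon of the side-chain ester, joined to C5 through C6–O1–C2–C3. The ring is therefore the 6-exo conjugate adduct of a C5 vinyl radical (from a (Z)-α-iodo-β-alkoxyacrylate) to an (E)-enoate. This is the only ring formed; the arene is bought as hydroxytyrosol.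
3. The enoate, already carrying the arylethyl ester, comes from cross-metathesis of a vinyl group with the acrylate of bis-silylated hydroxytyrosol; the iodoacrylate comes from oxa-Michael addition of the C2 hydroxyl to methyl propiolate, then iodination.
4. C2 and C3 are set together by an Evans syn-aldol of a crotonyl imide dienolate with acetaldehyde (the imide carbonyl becomes the CH2OH carbon); C4 is set in the key step.

Key step: step 11

Assumption: the SMILES is read as (2R,3R,4S), with the C2 methyl, C3 hydroxymethyl and C4 acetate arm mutually trans on the dihydropyran.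

**Step 1**
Reactants: 1 (4S)-4-benzyl-1,3-oxazolidin-2-one; 2 (2E)-but-2-enoyl chloride
Product: 3 (4S)-4-benzyl-3-[(2E)-but-2-enoyl]-1,3-oxazolidin-2-one
Conditions: n-BuLi, THF, −78 °C; then 2, −78 → 0 °C
Reagents that add atoms: none
Why: N-acylation of the lithiated oxazolidinone by an acid chloride is a standard imide formation and creates no stereocentre.

**Step 2**
Reactants: 3 (4S)-4-benzyl-3-[(2E)-but-2-enoyl]-1,3-oxazolidin-2-one; 4 acetaldehyde
Product: 7 (4S)-4-benzyl-3-[(2S,3R)-2-ethenyl-3-hydroxybutanoyl]-1,3-oxazolidin-2-one, via boron dienolate 5 (not isolated), via boron aldolate 6 (not isolated)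
Conditions: Bu2BOTf, Et3N, CH2Cl2, −78 → 0 °C; 4, −78 → 0 °C; then pH 7 buffer, MeOH, H2O2, 0 °C
Reagents that add atoms: dibutylboron triflate, CCCCB(CCCC)OS(=O)(=O)C(F)(F)F (its Bu2B group is carried only by intermediates 5 and 6)
Why: Evans syn-aldol reaction: γ-deprotonation gives the (Z)-boron dienolate 5, which should react at its α-carbon through a closed Zimmerman–Traxler chair whose face is fixed by the benzyl group of the auxiliary, giving the 2,3-syn (2S,3R) adduct whose two centres become C3 and C2 of the pyran.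

**Step 3**
Reactants: 7 (4S)-4-benzyl-3-[(2S,3R)-2-ethenyl-3-hydroxybutanoyl]-1,3-oxazolidin-2-one
Product: 8 (2R,3R)-2-ethenylbutane-1,3-diol
Conditions: LiBH4, MeOH (1 equiv), Et2O, 0 °C
Reagents that add atoms: none
Why: LiBH4 reduces the exocyclic carbonyl of an N-acyl oxazolidinone to the primary alcohol (reductive auxiliary removal) without touching the alkene or either stereocentre, and auxiliary 1 is recovered.

**Step 4**
Reactants: 8 (2R,3R)-2-ethenylbutane-1,3-diol
Product: 9 (2R,3R)-3-[(TBSO)methyl]pent-4-en-2-ol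
Conditions: TBSCl (1.05 equiv), imidazole, CH2Cl2, −20 → 0 °C
Reagents that add atoms: tert-butyldimethylsilyl chloride, CC(C)(C)[Si](C)(C)Cl
Why: a bulky chlorosilane silylates the primary hydroxyl much faster than the hindered secondary one, which stays free as the future ring oxygen O1.

**Step 5**
Reactants: 9 (2R,3R)-3-[(TBSO)methyl]pent-4-en-2-ol; 10 methyl prop-2-ynoate (methyl propiolate)
Product: 11 methyl (2E)-3-({(2R,3R)-3-[(TBSO)methyl]pent-4-en-2-yl}oxy)prop-2-enoate
Conditions: PMe3 (10 mol%), CH2Cl2, 0 °C → rt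
Reagents that add atoms: none
Why: phosphine-catalysed oxa-Michael addition of an alcohol to methyl propiolate gives the (E)-β-alkoxyacrylate and so forms the O1–C6 bond, the secondary hydroxyl being the only nucleophile in 9.

**Step 6**
Reactants: 11 methyl (2E)-3-({(2R,3R)-3-[(TBSO)methyl]pent-4-en-2-yl}oxy)prop-2-enoate
Product: 13 methyl (2Z)-2-iodo-3-({(2R,3R)-3-[(TBSO)methyl]pent-4-en-2-yl}oxy)prop-2-enoate, via iodoacetoxy adduct 12 (not isolated)
Conditions: NIS, AcOH, CH2Cl2, rt, dark; then Et3N, 0 °C → rt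
Reagents that add atoms: N-iodosuccinimide, O=C1CCC(=O)N1I; acetic acid, CC(=O)O (its acetoxy group is carried only by intermediate 12)
Why: iodoacetoxylation of the donor-substituted C=C bond followed by base-induced loss of acetic acid is the established route from β-alkoxyacrylates to (Z)-α-iodo-β-alkoxyacrylates, it places iodine cis to the ether oxygen as the ring closure needs, and the inductively deactivated monosubstituted alkene should react more slowly.

**Step 7**
Reactants: 14 hydroxytyrosol, 4-(2-hydroxyethyl)benzene-1,2-diol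
Product: 15 tert-butyl{2-[3,4-bis(TBSO)phenyl]ethoxy}dimethylsilane
Conditions: TBSCl (3.5 equiv), imidazole, DMF, rt
Reagents that add atoms: tert-butyldimethylsilyl chloride, CC(C)(C)[Si](C)(C)Cl
Why: exhaustive silylation masks the catechol, which would otherwise quench the radical chain of step 11 and be oxidised or iodinated along the way.

**Step 8**
Reactants: 15 tert-butyl{2-[3,4-bis(TBSO)phenyl]ethoxy}dimethylsilane
Product: 16 2-[3,4-bis(TBSO)phenyl]ethan-1-ol
Conditions: PPTS (cat.), EtOH, rt
Reagents that add atoms: none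
Why: acid-catalysed ethanolysis cleaves the primary alkyl silyl ether far faster than the aryl silyl ethers, whose oxygen is much less basic.

**Step 9**
Reactants: 16 2-[3,4-bis(TBSO)phenyl]ethan-1-ol; 17 prop-2-enoyl chloride (acryloyl chloride)
Product: 18 2-[3,4-bis(TBSO)phenyl]ethyl prop-2-enoate
Conditions: Et3N, CH2Cl2, −20 → 0 °C
Reagents that add atoms: none
Why: O-acylation of a primary alcohol by an acid chloride with an amine base is reliable and leaves the aryl silyl ethers intact.

**Step 10**
Reactants: 13 methyl (2Z)-2-iodo-3-({(2R,3R)-3-[(TBSO)methyl]pent-4-en-2-yl}oxy)prop-2-enoate; 18 2-[3,4-bis(TBSO)phenyl]ethyl prop-2-enoate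
Product: 19 2-[3,4-bis(TBSO)phenyl]ethyl (2E,4R,5R)-5-{[(1Z)-2-iodo-3-methoxy-3-oxoprop-1-en-1-yl]oxy}-4-[(TBSO)methyl]hex-2-enoate
Conditions: second-generation Hoveyda–Grubbs catalyst RuCl2(H2IMes)(=CH-C6H4-2-OiPr) (5–10 mol%), 18 (3 equiv), CH2Cl2, 40 °C
Reagents that add atoms: none
Why: olefin cross-metathesis of a terminal alkene that homodimerises slowly with an excess of an acrylate should be selective for the (E)-configured cross product, and the trisubstituted electron-poor iodoalkene and the silyl ethers are inert to the ruthenium carbene.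

**Step 11**
Reactants: 19 2-[3,4-bis(TBSO)phenyl]ethyl (2E,4R,5R)-5-{[(1Z)-2-iodo-3-methoxy-3-oxoprop-1-en-1-yl]oxy}-4-[(TBSO)methyl]hex-2-enoate
Product: 20 methyl (2R,3R,4S)-4-(2-{2-[3,4-bis(TBSO)phenyl]ethoxy}-2-oxoethyl)-2-methyl-3-[(TBSO)methyl]-3,4-dihydro-2H-pyran-5-carboxylate
Conditions: Bu3SnH (1.3 equiv), AIBN (cat.), benzene (0.01 M), 80 °C, syringe-pump addition of the hydride
Reagents that add atoms: none
Why: Bu3Sn• abstracts iodine from 19 to give a C5-centred vinyl radical (linear, conjugated with the ester), which adds to C4, the β-carbon of the (E)-enoate, and the α-ester radical so formed takes hydrogen from Bu3SnH to carry the chain. The closest known reaction type is the tin hydride-mediated cyclisation of vinyl iodides onto α,β-unsaturated esters (vinyl radical conjugate cyclisation). The dihydropyran ring (O1, C2, C3, C4, C5, C6) is closed in the 6-exo-trig mode, and because the radical carbon keeps its double bond to C6 the vinylogous carbonate O1–C6=C5–CO2Me appears in the product without any redox adjustment. The new C4 stereocentre is controlled by C2 and C3 through a chair-like transition state with the C2 methyl, the C3 silyloxymethyl group and the enoate arm all pseudo-equatorial, which should give the 3,4-trans (4S) product. The step needs cyclisation to outrun direct reduction of the vinyl radical and 1,5-hydrogen transfer from C3–H, which slow addition of the hydride at high dilution and the activated acceptor are meant to secure, and it needs 6-exo over 7-endo attack, which the polarity of the enoate secures. Since the vinyl radical is linear and the enoate geometry is lost on addition, minor (E)/(Z) isomers of either double bond of 19 should converge on the same product.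

**Step 12**
Reactants: 20 methyl (2R,3R,4S)-4-(2-{2-[3,4-bis(TBSO)phenyl]ethoxy}-2-oxoethyl)-2-methyl-3-[(TBSO)methyl]-3,4-dihydro-2H-pyran-5-carboxylate
Product: 21 methyl (2R,3R,4S)-4-{2-[2-(3,4-dihydroxyphenyl)ethoxy]-2-oxoethyl}-3-(hydroxymethyl)-2-methyl-3,4-dihydro-2H-pyran-5-carboxylate
Conditions: HF·pyridine, pyridine, THF, 0 °C → rt
Reagents that add atoms: none
Why: HF·pyridine cleaves the alkyl and both aryl Si–O bonds in one operation under weakly acidic, non-nucleophilic conditions that should leave both esters, the enol ether and the three stereocentres untouched and disfavour lactonisation of the freed primary alcohol onto the arylethyl ester.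

**Compound list**
1 | (4S)-4-benzyl-1,3-oxazolidin-2-one | O=C1N[C@@H](Cc2ccccc2)CO1 | starting material
2 | (2E)-but-2-enoyl chloride | C/C=C/C(=O)Cl | starting material
3 | (4S)-4-benzyl-3-[(2E)-but-2-enoyl]-1,3-oxazolidin-2-one | C/C=C/C(=O)N1C(=O)OC[C@@H]1Cc1ccccc1 | intermediate
4 | acetaldehyde | CC=O | starting material
5 | (4S)-4-benzyl-3-{(1Z)-1-[(dibutylboranyl)oxy]buta-1,3-dien-1-yl}-1,3-oxazolidin-2-one (boron dienolate) | C=C/C=C(\OB(CCCC)CCCC)N1C(=O)OC[C@@H]1Cc1ccccc1 | intermediate (not isolated)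
6 | (4S)-4-benzyl-3-{(2S,3R)-3-[(dibutylboranyl)oxy]-2-ethenylbutanoyl}-1,3-oxazolidin-2-one (boron aldolate) | CCCCB(CCCC)O[C@H](C)[C@H](C=C)C(=O)N1C(=O)OC[C@@H]1Cc1ccccc1 | intermediate (not isolated)
7 | (4S)-4-benzyl-3-[(2S,3R)-2-ethenyl-3-hydroxybutanoyl]-1,3-oxazolidin-2-one | O[C@H](C)[C@H](C=C)C(=O)N1C(=O)OC[C@@H]1Cc1ccccc1 | intermediate
8 | (2R,3R)-2-ethenylbutane-1,3-diol | O[C@H](C)[C@@H](CO)C=C | intermediate
9 | (2R,3R)-3-[(TBSO)methyl]pent-4-en-2-ol | O[C@H](C)[C@@H](CO[Si](C)(C)C(C)(C)C)C=C | intermediate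
10 | methyl prop-2-ynoate | C#CC(=O)OC | starting material
11 | methyl (2E)-3-({(2R,3R)-3-[(TBSO)methyl]pent-4-en-2-yl}oxy)prop-2-enoate | COC(=O)/C=C/O[C@H](C)[C@@H](CO[Si](C)(C)C(C)(C)C)C=C | intermediate
12 | methyl 3-acetoxy-2-iodo-3-({(2R,3R)-3-[(TBSO)methyl]pent-4-en-2-yl}oxy)propanoate (iodoacetoxy adduct, mixture at the two new centres) | COC(=O)C(I)C(OC(C)=O)O[C@H](C)[C@@H](CO[Si](C)(C)C(C)(C)C)C=C | intermediate (not isolated)
13 | methyl (2Z)-2-iodo-3-({(2R,3R)-3-[(TBSO)methyl]pent-4-en-2-yl}oxy)prop-2-enoate | COC(=O)/C(I)=C/O[C@H](C)[C@@H](CO[Si](C)(C)C(C)(C)C)C=C | intermediate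
14 | hydroxytyrosol, 4-(2-hydroxyethyl)benzene-1,2-diol | OCCc1ccc(O)c(O)c1 | starting material
15 | tert-butyl{2-[3,4-bis(TBSO)phenyl]ethoxy}dimethylsilane | CC(C)(C)[Si](C)(C)OCCc1ccc(O[Si](C)(C)C(C)(C)C)c(O[Si](C)(C)C(C)(C)C)c1 | intermediate
16 | 2-[3,4-bis(TBSO)phenyl]ethan-1-ol | OCCc1ccc(O[Si](C)(C)C(C)(C)C)c(O[Si](C)(C)C(C)(C)C)c1 | intermediate
17 | prop-2-enoyl chloride | C=CC(=O)Cl | starting material
18 | 2-[3,4-bis(TBSO)phenyl]ethyl prop-2-enoate | C=CC(=O)OCCc1ccc(O[Si](C)(C)C(C)(C)C)c(O[Si](C)(C)C(C)(C)C)c1 | intermediate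
19 | 2-[3,4-bis(TBSO)phenyl]ethyl (2E,4R,5R)-5-{[(1Z)-2-iodo-3-methoxy-3-oxoprop-1-en-1-yl]oxy}-4-[(TBSO)methyl]hex-2-enoate | COC(=O)/C(I)=C/O[C@H](C)[C@@H](CO[Si](C)(C)C(C)(C)C)/C=C/C(=O)OCCc1ccc(O[Si](C)(C)C(C)(C)C)c(O[Si](C)(C)C(C)(C)C)c1 | intermediate
20 | methyl (2R,3R,4S)-4-(2-{2-[3,4-bis(TBSO)phenyl]ethoxy}-2-oxoethyl)-2-methyl-3-[(TBSO)methyl]-3,4-dihydro-2H-pyran-5-carboxylate | COC(=O)C1=CO[C@H](C)[C@@H](CO[Si](C)(C)C(C)(C)C)[C@@H]1CC(=O)OCCc1ccc(O[Si](C)(C)C(C)(C)C)c(O[Si](C)(C)C(C)(C)C)c1 | intermediate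
21 | methyl (2R,3R,4S)-4-{2-[2-(3,4-dihydroxyphenyl)ethoxy]-2-oxoethyl}-3-(hydroxymethyl)-2-methyl-3,4-dihydro-2H-pyran-5-carboxylate | COC(=O)C1=CO[C@H](C)[C@@H](CO)[C@@H]1CC(=O)OCCc1ccc(O)c(O)c1 | target

**Step count and risks**
Total step count: 12. Longest linear sequence: 9 steps (steps 1–6, 10, 11, 12); steps 7–9 make acrylate 18.

Steps most likely to fail:

1. Step 11. The vinyl radical may abstract the hydrogen on the carbon that carries the silyloxymethyl group (1,5-hydrogen transfer) or be reduced before it cyclises, and the chair-like closure may discriminate the two faces of the enoate incompletely. The fallback sets out from 19 and comes back at 20, and closes the ring by an organonickel pathway in place of a radical one. Compound 19 would be treated with an excess of the zerovalent nickel complex Ni(cod)2 and Et3N in MeCN at room temperature. Oxidative addition into the C–I bond, 6-exo insertion of the tethered enoate into the alkenyl–nickel bond and protonation of the nickel enolate on aqueous NH4Cl work-up should give 20. No carbon radical is involved, so hydrogen transfer cannot compete. This fallback makes no new compound (F0).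

2. Step 10. Turnover may be slow at the alkene next to the branched carbon, so that the catalyst is spent on homodimerisation of acrylate 18. The fallback sets out from 13 and comes back at 19, and builds the enoate by carbonyl olefination. Lemieux–Johnson cleavage of the terminal alkene of 13 (OsO4 cat., NaIO4, 2,6-lutidine, dioxane–H2O) would give the aldehyde methyl (2Z)-3-({(2R,3R)-3-formyl-4-(TBSO)butan-2-yl}oxy)-2-iodoprop-2-enoate F1. Alcohol 16 would be esterified with (diethoxyphosphoryl)acetic acid (DCC, DMAP cat., CH2Cl2) to give the phosphonate 2-[3,4-bis(TBSO)phenyl]ethyl (diethoxyphosphoryl)acetate F2. Horner–Wadsworth–Emmons olefination of F1 with F2 under Masamune–Roush conditions (LiCl, iPr2NEt, MeCN, 0 °C) should give the (E)-enoate 19 without epimerising the α-branched aldehyde.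

3. Step 6. Iodoacetoxylation of the terminal alkene may compete with that of the acrylate double bond. The fallback sets out from 11 and comes back at 19, and moves the halogenation behind the fragment coupling so that it meets no isolated alkene. Cross-metathesis of 11 with 18 (catalyst and conditions of step 10) would give 2-[3,4-bis(TBSO)phenyl]ethyl (2E,4R,5R)-5-{[(1E)-3-methoxy-3-oxoprop-1-en-1-yl]oxy}-4-[(TBSO)methyl]hex-2-enoate F3. Its only nucleophilic C=C bond is that of the β-alkoxyacrylate, since the enoate is electron-poor and the arene is flanked by bulky silyloxy groups. NIS and AcOH in CH2Cl2 would then give 2-[3,4-bis(TBSO)phenyl]ethyl (2E,4R,5R)-5-(1-acetoxy-2-iodo-3-methoxy-3-oxopropoxy)-4-[(TBSO)methyl]hex-2-enoate F4 (not isolated), from which Et3N eliminates acetic acid to give 19.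

**Further compounds**
F0 | step 11 | none | none
F1 | step 10 | methyl (2Z)-3-({(2R,3R)-3-formyl-4-(TBSO)butan-2-yl}oxy)-2-iodoprop-2-enoate | COC(=O)/C(I)=C/O[C@H](C)[C@@H](CO[Si](C)(C)C(C)(C)C)C=O
F2 | step 10 | 2-[3,4-bis(TBSO)phenyl]ethyl (diethoxyphosphoryl)acetate | CCOP(=O)(OCC)CC(=O)OCCc1ccc(O[Si](C)(C)C(C)(C)C)c(O[Si](C)(C)C(C)(C)C)c1
F3 | step 6 | 2-[3,4-bis(TBSO)phenyl]ethyl (2E,4R,5R)-5-{[(1E)-3-methoxy-3-oxoprop-1-en-1-yl]oxy}-4-[(TBSO)methyl]hex-2-enoate | COC(=O)/C=C/O[C@H](C)[C@@H](CO[Si](C)(C)C(C)(C)C)/C=C/C(=O)OCCc1ccc(O[Si](C)(C)C(C)(C)C)c(O[Si](C)(C)C(C)(C)C)c1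
F4 | step 6 | 2-[3,4-bis(TBSO)phenyl]ethyl (2E,4R,5R)-5-(1-acetoxy-2-iodo-3-methoxy-3-oxopropoxy)-4-[(TBSO)methyl]hex-2-enoate | COC(=O)C(I)C(OC(C)=O)O[C@H](C)[C@@H](CO[Si](C)(C)C(C)(C)C)/C=C/C(=O)OCCc1ccc(O[Si](C)(C)C(C)(C)C)c(O[Si](C)(C)C(C)(C)C)c1
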